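Assumption: the hydrogen sulfate drawn is taken as the target; because such monoesters are strong acids that are normally kept as salts, the acid form is released only in the last operation, by cation exchange.

## Structural features

The target is a flavonol: ring A (the benzo ring, C4a to C8a) is fused to the pyranone ring C (O1, C2, C3, C4), and ring B, a 4-hydroxy-3-methoxyphenyl group, is bonded to C2. Ring A carries a free hydroxyl at C5, hydrogen-bonded to the C4 carbonyl, and a methoxy group at C7; C3 carries the sulfate monoester. There is no stereocentre, so the problem is one of regiochemistry and of telling five oxygen functions apart. The sulfate on the enolic O3 is the fragile group: it is lost by acid-catalysed solvolysis and would not survive Lewis-acidic deprotection. The anion of a 3-hydroxyflavone is also sensitive to air. The real difficulty is to place one sulfate on O3 while O5 and O4' end up free and O7 and O3' methylated, and to have C3 oxygenated at all, since most flavone syntheses leave it as C–H. The key step uses the fact that C4 is an aldehyde-level carbon attached to C4a, ortho to the phenolic O1 of ring A, while C2–C3 is a two-carbon unit with ring B on C2 and oxygen on C3. That unit is an aryl-substituted silyl ynol ether, and its silyl group marks O3 for the later sulfation.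

## Logic of the disconnections

**13 to 11 (through 12).** The two O–benzyl bonds at O5 and O4' are restored and the proton is exchanged for an ammonium ion. The sulfate tolerates neither acid nor Lewis acid, so the last protecting groups must be ones that leave by neutral hydrogenolysis. In 11 both phenols are masked, so the position of the sulfate is unambiguous. The forward step must spare the S–O bond and the C2–C3 double bond, and the acid form must be released cold and briefly.

**11 to 10.** The O3–S bond is cut. The most fragile group should enter as late as possible, and in 10 the hydroxyl on C3 is the only free one. No regiochemical question remains. The demand is a sulfating agent that reaches a hydrogen-bonded, flanked enolic hydroxyl under basic conditions.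

**10 to 9.** The hydrogen on O3 is replaced by a triisopropylsilyl group. 9 is the direct product of the ring-forming step, and silicon is orthogonal to benzyl, so O3 is set apart from O5 and O4' from the moment ring C exists. The forward step needs a fluoride source that is buffered against base-induced oxidation of the flavonol anion.

**9 to 3 and 8 (key disconnection).** C4–C3 and O1–C2 are cut. This removes ring C, the link between rings A and B, and the C3 oxygen in one operation, and it gives two fragments of similar size, each two steps from a commercial compound. The design of both fragments is kept for these reasons: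
- the benzyl ether on 3 leaves a single directing hydroxyl, and both positions ortho to the formyl group carry oxygen, so only the formyl C–H bond can be activated;
- the bulky silyl group on 8 gives the most robust ynol ether.

The forward step demands the right orientation of alkyne insertion and a medium in which the acid-sensitive 8 survives. The oxidant system is therefore buffered and 8 is added slowly.

**8 to 5 (through 7 and 6), and 5 to 4.** The O–Si bond and the C(sp)–O bond are cut, which leads back to a terminal alkyne. Oxidation of an acetylide to an ynolate and O-silylation is an established one-flask operation. The demand is silylation at oxygen, which the bulky silyl triflate ensures. 5 comes from 4 by a one-carbon homologation of the formyl group; 4 is commercial.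

**3 to 2 to 1.** The O–benzyl bond is cut first, then the O7–methyl bond. 2 is symmetric, so mono-benzylation has no regiochemical issue, and chelation of the remaining hydroxyl should stop it at the monoether. The methylation of 1 must select the hydroxyl para to the formyl group; this is the one selectivity in the early part that rests on relative acidity alone.

## Other disconnections considered

**Alternative 1:** The cut is C4a–C5, inside ring A, so the aromatic ring itself is made in the key step. Pyrone A1 hides a polyketide chain. Mg(OMe)2 in methanol would open the lactone, and the carbon between the two ketone groups would then attack the ester carbon in a Claisen condensation; aromatisation would give aryl ketone A2.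
- In favour: the oxygen pattern of ring A is correct by construction. The 7-methoxy group is the pyrone methoxy group and the two flanking oxygens are equivalent free phenols. Neither the selective methylation of step 1 nor a benzyl group on O5 is needed; on this point the alternative is better than the chosen plan.
- Also in favour: it needs no transition metal and no oxidant, and the C3 oxygen arrives at its final oxidation level (as an acetal-protected enol). On the C3 oxygen it is the equal of the chosen plan.
- Against: the key step makes ring A, not ring C. After A2, ring C must still be closed and brought to the flavone level, and the acetal must be removed with acid before sulfation.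
- Against: A1 is a polycarbonyl compound with an alkoxy enone that methoxide could attack, and it must be built by a linear sequence of acylations on a preformed pyrone.
- Comparison: the ionic Claisen closure is mechanistically safer than the proposed annulation. The chosen plan is more convergent, forms two skeletal bonds instead of one in its key step, and is estimated to be one to two steps shorter.

**Alternative 2:** The cut is C3–C4. Dialdehyde A3, an ether of 3, would be treated with the carbene from a triazolium salt and DBU. The acyl anion equivalent formed at one formyl group would add to the other and close ring C as ketol A4.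
- In favour: no metal, no oxidant, room temperature, and the same ring A building block 3. The C3 oxygen arrives with the ring closure, as in the chosen plan (equal), and as a free hydroxyl, so no desilylation would be needed (one step better at that stage).
- Also in favour: which formyl group becomes the acyl anion matters little, because both possible ketols should converge on 10 after oxidation. The reaction type is established for chromanones, which is better precedent than the chosen key step has.
- Against: A4 is a dihydroflavonol. A dehydrogenation to 10 is needed, and two stereocentres are made only to be destroyed.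
- Against: A3 is the weak point. An aldehyde that carries both an aryl and an aryloxy group on its alpha carbon enolises easily, can expel the phenoxide and is prone to oxidation. Its preparation from 3 would need an O-alkylation and an adjustment of oxidation level next to a second formyl group.
- Comparison: one skeletal bond is formed against two, and the route is estimated to be three to four steps longer.

**Alternative 3:** C4 is removed as carbon monoxide, cutting C4a–C4, C4–C3 and O1–C2. Iodophenol A5, CO and alkyne 5 would be joined by PdCl2(PPh3)2 (divalent palladium, reduced in the flask to zerovalent palladium). The sequence is oxidative addition, CO insertion, coupling with the alkyne and 6-endo addition of the phenol, giving flavone A6.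
- In favour: it is a known three-component reaction and forms three bonds. It uses 5 as it stands, so the acid-sensitive 8 and step 4 are not needed; this is a real gain in robustness.
- Against: C3 arrives as C–H, so A6 needs a separate oxidation at C3 to reach 10. A 5-exo attack of the phenol can compete with the 6-endo closure.
- Against: in A5 the iodine lies between two oxygen substituents on an electron-rich ring, which slows oxidative addition. Making A5 requires iodination at the most hindered of several activated positions. CO must be handled.
- Comparison: on step count the alternative is the equal of the chosen plan, and on precedent it is the better. On structure the chosen plan is the better, because it sets the oxidation level of C3 and distinguishes O3 in the ring-forming event itself.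

Key step: step 5

## Route

Step 1
Reactants: 1 2,4,6-trihydroxybenzaldehyde
Product: 2 2,6-dihydroxy-4-methoxybenzaldehyde
Conditions: Me2SO4 (1.0 equiv), K2CO3 (1.0 equiv), acetone, 0 °C to rt
Reagents that add atoms: dimethyl sulfate, COS(=O)(=O)OC
Why: Williamson ether synthesis (SN2); the hydroxyl para to the formyl group is the most acidic and is not held in a hydrogen bond to the formyl oxygen, so one equivalent of base and of methylating agent should put the methyl group on O4, after which the remaining hydroxyls are less acidic and chelated.

Step 2
Reactants: 2 2,6-dihydroxy-4-methoxybenzaldehyde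
Product: 3 2-(benzyloxy)-6-hydroxy-4-methoxybenzaldehyde
Conditions: BnBr (1.05 equiv), K2CO3 (1.1 equiv), DMF, rt
Reagents that add atoms: benzyl bromide, BrCc1ccccc1
Why: Williamson ether synthesis on a symmetric diol; the two hydroxyls are equivalent, and once one is benzylated the other is locked in a strong hydrogen bond to the formyl oxygen, which should stop the reaction at the monoether.

Step 3
Reactants: 4 4-(benzyloxy)-3-methoxybenzaldehyde
Product: 5 1-(benzyloxy)-4-ethynyl-2-methoxybenzene
Conditions: dimethyl (1-diazo-2-oxopropyl)phosphonate (1.3 equiv), K2CO3 (2 equiv), MeOH, 0 °C to rt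
Reagents that add atoms: dimethyl (1-diazo-2-oxopropyl)phosphonate, CC(=O)C(=[N+]=[N-])P(=O)(OC)OC
Why: Seyferth–Gilbert homologation with the Ohira–Bestmann reagent; methanolysis of the reagent gives the diazomethylphosphonate anion, which olefinates the aldehyde, and loss of N2 with a 1,2-hydride shift gives the terminal alkyne under conditions that do not touch the benzyl ether.

Step 4
Reactants: 5 1-(benzyloxy)-4-ethynyl-2-methoxybenzene
Product: 8 {[(4-benzyloxy-3-methoxyphenyl)ethynyl]oxy}tri(propan-2-yl)silane, via lithium (4-benzyloxy-3-methoxyphenyl)acetylide 6 (not isolated), via lithium 2-(4-benzyloxy-3-methoxyphenyl)ethyn-1-olate 7 (not isolated)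
Conditions: LiN(SiMe3)2, THF, −78 °C; LiOOtBu (from t-BuOOH and LiN(SiMe3)2), −78 to 0 °C; TIPSOTf, −78 to 0 °C
Reagents that add atoms: tert-butyl hydroperoxide, CC(C)(C)OO; triisopropylsilyl trifluoromethanesulfonate, CC(C)[Si](OS(=O)(=O)C(F)(F)F)(C(C)C)C(C)C
Why: Electrophilic oxygen transfer from LiOOtBu to the lithium acetylide 6 gives the ynolate 7 with loss of tert-butoxide, and the bulky silyl triflate then reacts at oxygen and not at carbon; this is the established one-flask conversion of terminal alkynes into silyl ynol ethers.

Step 5
Reactants: 3 2-(benzyloxy)-6-hydroxy-4-methoxybenzaldehyde; 8 {[(4-benzyloxy-3-methoxyphenyl)ethynyl]oxy}tri(propan-2-yl)silane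
Product: 9 5-(benzyloxy)-2-[4-(benzyloxy)-3-methoxyphenyl]-7-methoxy-3-{[tri(propan-2-yl)silyl]oxy}-4H-chromen-4-one
Conditions: [Cp*RhCl2]2 (2.5 mol %), Cu(OAc)2 (anhydrous, 2.2 equiv), K2CO3 (2.2 equiv), 4 Å MS, toluene, 80 °C, 8 (1.5 equiv) added over 4 h, Ar
Reagents that add atoms: none
Why: Proposed new method: Cp*Rh(OAc)2, formed from [Cp*RhCl2]2 and acetate, should bind the phenoxide of 3 and cleave the formyl C–H bond by concerted metalation–deprotonation to a five-membered O,C-chelated acyl complex of trivalent rhodium; syn insertion of 8 into the Rh–acyl bond forms C4–C3 and a seven-membered oxa-rhodacycle, C–O reductive elimination forms O1–C2, and Cu(OAc)2 returns the monovalent rhodium to the trivalent state. The closest known reaction type is the rhodium-catalysed oxidative annulation of salicylaldehydes with internal alkynes to 2,3-disubstituted chromones, supported by trivalent-rhodium C–H annulations of other heteroatom-substituted alkynes such as ynamides; a silyl ynol ether has not been used in this role. Ring C, six-membered, is closed by a formal [4+2] oxidative annulation in which the ring-closing event is the C–O reductive elimination, and no stereocentre is formed. The required orientation (acyl carbon to the silyloxy-bearing alkyne carbon, rhodium to the aryl-bearing one) follows from the ketene-like polarisation of 8, whose oxygen-bearing carbon is the electrophilic one, and from the preference of rhodium for an aryl-substituted vinyl carbon, so both effects point the same way. Both positions ortho to the formyl group of 3 carry oxygen, so no aryl C–H bond competes, and the benzyl ether leaves a single directing hydroxyl. The main chemoselectivity demand is that insertion must outrun protonation of 8 to a ketene by the acetic acid released on reoxidation; solid K2CO3, molecular sieves, anhydrous Cu(OAc)2 and slow addition of 8 are meant to secure this. The moderate temperature that an electron-rich alkyne should allow also disfavours decarbonylation at the acyl rhodium stage.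

Step 6
Reactants: 9 5-(benzyloxy)-2-[4-(benzyloxy)-3-methoxyphenyl]-7-methoxy-3-{[tri(propan-2-yl)silyl]oxy}-4H-chromen-4-one
Product: 10 5-(benzyloxy)-2-[4-(benzyloxy)-3-methoxyphenyl]-3-hydroxy-7-methoxy-4H-chromen-4-one
Conditions: Bu4NF (1.1 equiv), AcOH (1.1 equiv), THF, 0 °C
Reagents that add atoms: none
Why: Fluoride-induced cleavage of a silyl enol ether; the 3-oxide of a flavone is a stabilised leaving group, so desilylation should be fast at 0 °C, and acetic acid buffers the medium so that the air-sensitive flavonol anion does not build up, while benzyl and methyl ethers are inert.

Step 7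
Reactants: 10 5-(benzyloxy)-2-[4-(benzyloxy)-3-methoxyphenyl]-3-hydroxy-7-methoxy-4H-chromen-4-one
Product: 11 triethylammonium 5-(benzyloxy)-2-[4-(benzyloxy)-3-methoxyphenyl]-7-methoxy-4-oxo-4H-chromen-3-yl sulfate
Conditions: SO3·NMe3 (4 equiv), Et3N (8 equiv), DMF, 60 °C, Ar
Reagents that add atoms: sulfur trioxide–trimethylamine complex, C[N+](C)(C)S(=O)(=O)[O-]; triethylamine, CCN(CC)CC
Why: O-Sulfonation with a sulfur trioxide–amine complex; 10 has a single free hydroxyl, triethylamine breaks its hydrogen bond to the C4 carbonyl by deprotonation, and the monoester is obtained as a base-stable triethylammonium salt that can be chromatographed.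

Step 8
Reactants: 11 triethylammonium 5-(benzyloxy)-2-[4-(benzyloxy)-3-methoxyphenyl]-7-methoxy-4-oxo-4H-chromen-3-yl sulfate
Product: 13 5-hydroxy-2-(4-hydroxy-3-methoxyphenyl)-7-methoxy-4-oxo-4H-chromen-3-yl hydrogen sulfate (rhamnazin 3-O-sulfate), via triethylammonium rhamnazin 3-O-sulfate 12 (not isolated)
Conditions: H2 (1 atm), 10% Pd/C, MeOH–THF, rt; filter, evaporate; Dowex 50W-X8 (H+ form), H2O, 0 °C; freeze-dry
Reagents that add atoms: none
Why: Hydrogenolysis of the two aryl benzyl ethers over Pd/C is a neutral process that should leave the hexavalent sulfur of the sulfate, the methyl ethers and the chromone double bond untouched; brief contact of salt 12 with a sulfonic acid resin in cold water then replaces triethylammonium by a proton, and immediate freeze-drying limits acid-catalysed solvolysis of the sulfate.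

## Compound list

1 | 2,4,6-trihydroxybenzaldehyde | O=Cc1c(O)cc(O)cc1O | starting material
2 | 2,6-dihydroxy-4-methoxybenzaldehyde | COc1cc(O)c(C=O)c(O)c1 | intermediate
3 | 2-(benzyloxy)-6-hydroxy-4-methoxybenzaldehyde | COc1cc(O)c(C=O)c(OCc2ccccc2)c1 | intermediate
4 | 4-(benzyloxy)-3-methoxybenzaldehyde | COc1cc(C=O)ccc1OCc1ccccc1 | starting material
5 | 1-(benzyloxy)-4-ethynyl-2-methoxybenzene | COc1cc(C#C)ccc1OCc1ccccc1 | intermediate
6 | lithium (4-benzyloxy-3-methoxyphenyl)acetylide | [Li+].[C-]#Cc1ccc(OCc2ccccc2)c(OC)c1 | intermediate (not isolated)
7 | lithium 2-(4-benzyloxy-3-methoxyphenyl)ethyn-1-olate | [Li+].[O-]C#Cc1ccc(OCc2ccccc2)c(OC)c1 | intermediate (not isolated)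
8 | {[(4-benzyloxy-3-methoxyphenyl)ethynyl]oxy}tri(propan-2-yl)silane | COc1cc(C#CO[Si](C(C)C)(C(C)C)C(C)C)ccc1OCc1ccccc1 | intermediate
9 | 5-(benzyloxy)-2-[4-(benzyloxy)-3-methoxyphenyl]-7-methoxy-3-{[tri(propan-2-yl)silyl]oxy}-4H-chromen-4-one | COc1cc(OCc2ccccc2)c2c(=O)c(O[Si](C(C)C)(C(C)C)C(C)C)c(-c3ccc(OCc4ccccc4)c(OC)c3)oc2c1 | intermediate
10 | 5-(benzyloxy)-2-[4-(benzyloxy)-3-methoxyphenyl]-3-hydroxy-7-methoxy-4H-chromen-4-one | COc1cc(OCc2ccccc2)c2c(=O)c(O)c(-c3ccc(OCc4ccccc4)c(OC)c3)oc2c1 | intermediate
11 | triethylammonium 5-(benzyloxy)-2-[4-(benzyloxy)-3-methoxyphenyl]-7-methoxy-4-oxo-4H-chromen-3-yl sulfate | COc1cc(OCc2ccccc2)c2c(=O)c(OS(=O)(=O)[O-])c(-c3ccc(OCc4ccccc4)c(OC)c3)oc2c1.CC[NH+](CC)CC | intermediate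
12 | triethylammonium 5-hydroxy-2-(4-hydroxy-3-methoxyphenyl)-7-methoxy-4-oxo-4H-chromen-3-yl sulfate | COc1cc(O)c2c(=O)c(OS(=O)(=O)[O-])c(-c3ccc(O)c(OC)c3)oc2c1.CC[NH+](CC)CC | intermediate (not isolated)
13 | 5-hydroxy-2-(4-hydroxy-3-methoxyphenyl)-7-methoxy-4-oxo-4H-chromen-3-yl hydrogen sulfate (rhamnazin 3-O-sulfate) | COc1cc(O)c2c(=O)c(OS(=O)(=O)O)c(-c3ccc(O)c(OC)c3)oc2c1 | target

## Step count and least certain steps

Total: 8 steps. Longest linear sequence: 6 steps (steps 1, 2, 5, 6, 7, 8; the branch through steps 3 and 4 is equally long).

**Step 5 (key step, proposed new method).**
- Most likely failure: loss of 8 by protonation at its aryl-bearing carbon to a ketene before it meets the acyl rhodium species. The acid sources are the acetic acid released on reoxidation and the phenol of 3, and ynol ethers are among the most acid-sensitive alkynes.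
- Less likely: insertion in the opposite sense, or decarbonylation at the acyl rhodium stage. Either would take material off the path to 9.
- Fallback (known reactions only): it sets out from 3 and 6 (made from 5 as in step 4) and rejoins the route at 10. Two equivalents of 6 are added to 3 in THF, the first being consumed by the phenol, to give racemic propargylic alcohol F1. MnO2 in CH2Cl2 oxidises it to ynone F2. Et2NH in ethanol brings about conjugate addition and 6-endo closure to flavone F3. Dimethyldioxirane in acetone–CH2Cl2 epoxidises the C2–C3 double bond to epoxide F4, and a trace of p-TsOH opens it to 10. This costs three more steps and gives up the silyl marker, which is not needed because 10 has only one free hydroxyl.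

**Step 4.**
- Most likely failure: incomplete oxygen transfer from LiOOtBu to the electron-rich aryl acetylide, and hydrolytic loss of the ynol ether during isolation on silica.
- Fallback: it sets out from 4 and rejoins at 7. Oxidative esterification of 4 (I2, KOH, MeOH) gives methyl ester F5. In a Kowalski-type homologation, LiCHBr2 (from CH2Br2 and lithium 2,2,6,6-tetramethylpiperidide, THF, −78 °C) adds to the ester, and loss of methoxide followed by deprotonation gives dibromo enolate F6. n-BuLi exchanges one bromine, and migration of the aryl group with loss of LiBr gives 7, which is silylated in the same flask as in step 4 to give 8.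

**Step 1.**
- Most likely failure: poor site selectivity and over-alkylation. At any moment one of the two ortho hydroxyls is outside the hydrogen bond and competes with the para hydroxyl.
- Fallback: it sets out from 1 and rejoins at 2. Exhaustive methylation (Me2SO4 in excess, K2CO3, acetone, reflux) gives 2,4,6-trimethoxybenzaldehyde F7. AlCl3 in excess in CH2Cl2 then cleaves the two methyl ethers ortho to the formyl group through the aluminium chelate and leaves the para ether, giving 2. Regiocontrol then comes from chelation instead of from relative acidity.

**Step 8.**
- Most likely failure: stalling of the hydrogenolysis, since traces of free amine from the salt can moderate the Pd surface, and solvolytic loss of the sulfate once the acid form is concentrated.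
- Fallback: it sets out from 10 and rejoins at 13. 2,2,2-Trichloroethyl chlorosulfate with Et3N and DMAP in THF gives the neutral 2,2,2-trichloroethyl sulfate diester F8. Pd/C with HCO2NH4 in MeOH removes the trichloroethyl group by reductive fragmentation and both benzyl ethers by transfer hydrogenolysis, in a buffered medium that never becomes acidic, giving ammonium salt F9. Cold exchange on the acid resin as in step 8 gives 13.
- If the acid form proves too labile to store, 12 or F9 is the form to keep, and the proton exchange is left to the point of use.

## Further compounds

F1 | step 5 | racemic 1-[2-(benzyloxy)-6-hydroxy-4-methoxyphenyl]-3-[4-(benzyloxy)-3-methoxyphenyl]prop-2-yn-1-ol | COc1cc(O)c(C(O)C#Cc2ccc(OCc3ccccc3)c(OC)c2)c(OCc2ccccc2)c1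
F2 | step 5 | 1-[2-(benzyloxy)-6-hydroxy-4-methoxyphenyl]-3-[4-(benzyloxy)-3-methoxyphenyl]prop-2-yn-1-one | COc1cc(O)c(C(=O)C#Cc2ccc(OCc3ccccc3)c(OC)c2)c(OCc2ccccc2)c1
F3 | step 5 | 5-(benzyloxy)-2-[4-(benzyloxy)-3-methoxyphenyl]-7-methoxy-4H-chromen-4-one | COc1cc(OCc2ccccc2)c2c(=O)cc(-c3ccc(OCc4ccccc4)c(OC)c3)oc2c1
F4 | step 5 | racemic cis-fused 2,3-epoxide of F3, 5-(benzyloxy)-2-[4-(benzyloxy)-3-methoxyphenyl]-2,3-epoxy-7-methoxy-2,3-dihydro-4H-chromen-4-one (one enantiomer drawn) | COc1cc(OCc2ccccc2)c2C(=O)[C@@H]3O[C@]3(c3ccc(OCc4ccccc4)c(OC)c3)Oc2c1
F5 | step 4 | methyl 4-(benzyloxy)-3-methoxybenzoate | COC(=O)c1ccc(OCc2ccccc2)c(OC)c1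
F6 | step 4 | lithium 1-[4-(benzyloxy)-3-methoxyphenyl]-2,2-dibromoethen-1-olate | [Li+].[O-]C(=C(Br)Br)c1ccc(OCc2ccccc2)c(OC)c1
F7 | step 1 | 2,4,6-trimethoxybenzaldehyde | COc1cc(OC)c(C=O)c(OC)c1
F8 | step 8 | 5-(benzyloxy)-2-[4-(benzyloxy)-3-methoxyphenyl]-7-methoxy-4-oxo-4H-chromen-3-yl 2,2,2-trichloroethyl sulfate | COc1cc(OCc2ccccc2)c2c(=O)c(OS(=O)(=O)OCC(Cl)(Cl)Cl)c(-c3ccc(OCc4ccccc4)c(OC)c3)oc2c1
F9 | step 8 | ammonium 5-hydroxy-2-(4-hydroxy-3-methoxyphenyl)-7-methoxy-4-oxo-4H-chromen-3-yl sulfate | COc1cc(O)c2c(=O)c(OS(=O)(=O)[O-])c(-c3ccc(O)c(OC)c3)oc2c1.[NH4+]
A1 | alternative 1 | 6-[(3Z)-4-(4-benzyloxy-3-methoxyphenyl)-3-(methoxymethoxy)-2-oxobut-3-en-1-yl]-4-methoxy-2H-pyran-2-one | COc1cc(CC(=O)/C(OCOC)=C/c2ccc(OCc3ccccc3)c(OC)c2)oc(=O)c1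
A2 | alternative 1 | (2Z)-3-(4-benzyloxy-3-methoxyphenyl)-1-(2,6-dihydroxy-4-methoxyphenyl)-2-(methoxymethoxy)prop-2-en-1-one | COc1cc(O)c(C(=O)/C(OCOC)=C/c2ccc(OCc3ccccc3)c(OC)c2)c(O)c1
A3 | alternative 2 | racemic 2-(benzyloxy)-6-{1-[4-(benzyloxy)-3-methoxyphenyl]-2-oxoethoxy}-4-methoxybenzaldehyde | COc1cc(OCc2ccccc2)c(C=O)c(OC(C=O)c2ccc(OCc3ccccc3)c(OC)c2)c1
A4 | alternative 2 | racemic trans-5-(benzyloxy)-2-(4-benzyloxy-3-methoxyphenyl)-3-hydroxy-7-methoxychroman-4-one (2R,3R enantiomer drawn) | COc1cc(ccc1OCc1ccccc1)[C@@H]1[C@H](C(=O)c2c(OCc3ccccc3)cc(OC)cc2O1)O
A5 | alternative 3 | 3-(benzyloxy)-2-iodo-5-methoxyphenol | COc1cc(O)c(I)c(OCc2ccccc2)c1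
A6 | alternative 3 | 5-(benzyloxy)-2-(4-benzyloxy-3-methoxyphenyl)-7-methoxy-4H-chromen-4-one | COc1cc(OCc2ccccc2)c2c(=O)cc(-c3ccc(OCc4ccccc4)c(OC)c3)oc2c1
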